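**Retrosynthetic overview**

1. The trans-diaxial diol is taken back to a β-epoxide and then to a ring-A cyclohexene; nothing else is adjusted after the key step.
2. Key disconnection: two σ-bonds of the bromocyclohexane ring (quaternary C(Me)–ring-fusion CH, and CHBr–CH2) are cut as an intramolecular Diels–Alder reaction of a norbornane-bound 1,7,9-decatriene: dienophile (E)-BrCH=C(Me)–, diene (E)-CH=C(Me)–CH=CH2.
3. Enabling feature: in the bromocyclohexane ring (ring A) the C(Me)(OH)–CH(OH) pair is a masked C=C lying opposite the C(Me)(quaternary)–CHBr bond (a cyclohexene retron), and the two ring-fusion atoms are already joined through the neighbouring cyclohexane (ring B) by the four-atom chain CH2–CH2–bridgehead C–norbornane CH, which is the tether.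
4. The norbornane comes from an ester-tethered Diels–Alder reaction of a 1,2-disubstituted cyclopentadiene with an (E)-3-methoxyacrylate (temporary δ-lactone, opened again later); it is resolved as an (S)-1-phenylethylamide.
5. Ring order: cyclopentene (bought) → norbornane (plus temporary lactone) → ring B and, completed by the second σ-bond, ring A last.

Key step: step 16

Remark: the two diastereomeric amides of step 7 are taken to be separable; the one whose norbornene part has the configuration drawn (to be assigned by X-ray against the known (S)-centre) is carried on, and (E)-3-methoxyacrylic acid is taken as purchasable.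

**Route**

Step 1
Reactants: 1 cyclopentanone; 2 acetone
Product: 3 2-(propan-2-ylidene)cyclopentan-1-one
Conditions: KOH (aq.), acetone (large excess), 23 °C to reflux
Reagents that add atoms: acetone (2), CC(C)=O
Why: crossed aldol condensation of the cyclopentanone enolate with acetone and E1cB loss of water should give the conjugated exocyclic enone.

Step 2
Reactants: 3 2-(propan-2-ylidene)cyclopentan-1-one
Product: 4 2-isopropylcyclopent-2-en-1-one
Conditions: HBr (48 % aq., cat.), n-BuOH, reflux
Reagents that add atoms: none
Why: acid-catalysed alkene isomerisation through the dienol should move the double bond into the ring, the endocyclic 2-alkylcyclopent-2-enone being the thermodynamic isomer in this series.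

Step 3
Reactants: 4 2-isopropylcyclopent-2-en-1-one; 5 ethyl acetate
Product: 6 ethyl 2-(1-hydroxy-2-isopropylcyclopent-2-en-1-yl)acetate (racemic)
Conditions: LDA, THF, −78 °C; then 4, −78 °C; aqueous work-up
Reagents that add atoms: ethyl acetate (5), CCOC(C)=O
Why: kinetic 1,2-addition (aldol-type) of the lithium ester enolate to the enone carbonyl at −78 °C; the new carbinol centre is racemic and is destroyed in step 6.

Step 4
Reactants: 6 ethyl 2-(1-hydroxy-2-isopropylcyclopent-2-en-1-yl)acetate
Product: 7 1-(2-hydroxyethyl)-2-isopropylcyclopent-2-en-1-ol (racemic)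
Conditions: LiAlH4, Et2O, 0 °C
Reagents that add atoms: none
Why: hydride reduction of the ester to the primary alcohol leaves the tertiary allylic alcohol and the alkene untouched.

Step 5
Reactants: 7 1-(2-hydroxyethyl)-2-isopropylcyclopent-2-en-1-ol; 8 (E)-3-methoxyacrylic acid
Product: 9 2-(1-hydroxy-2-isopropylcyclopent-2-en-1-yl)ethyl (E)-3-methoxyacrylate (racemic)
Conditions: EDC·HCl, DMAP (cat.), CH2Cl2, 0 to 23 °C
Reagents that add atoms: (E)-3-methoxyacrylic acid (8), CO/C=C/C(O)=O
Why: Steglich esterification acylates only the primary hydroxyl and so attaches the dienophile through the future temporary tether.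

Step 6
Reactants: 9 2-(1-hydroxy-2-isopropylcyclopent-2-en-1-yl)ethyl (E)-3-methoxyacrylate
Product: 11 racemic 1-(2-hydroxyethyl)-6-isopropyl-3-endo-methoxybicyclo[2.2.1]hept-5-ene-2-exo-carboxylic acid δ-lactone, via cyclopentadienyl ester 10 (not isolated)
Conditions: CSA (cat.), 4 Å MS, PhMe, 23 °C; then K2CO3 (solid), BHT, PhMe (0.01 M), 170 °C, sealed tube
Reagents that add atoms: none
Why: acid-catalysed E1 dehydration of the tertiary allylic alcohol gives the cyclopentadiene, whose tautomers interconvert by [1,5]-H shifts while only the 1-tethered one can cyclise (ester-tethered intramolecular Diels–Alder reaction); the four-atom tether can span the bridgehead and the adjacent carbon only with the carbonyl exo, so the (E)-alkene places OMe endo and the four new stereocentres are fixed relative to one another.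

Step 7
Reactants: 11 racemic norbornene δ-lactone; 12 (S)-1-phenylethylamine
Product: 13 N-[(S)-1-phenylethyl]-1-(2-hydroxyethyl)-6-isopropyl-3-endo-methoxybicyclo[2.2.1]hept-5-ene-2-exo-carboxamide (single diastereomer)
Conditions: (S)-1-phenylethylamine (neat), 2-hydroxypyridine (cat.), 90 °C; then separation of the two diastereomers (chromatography or crystallisation)
Reagents that add atoms: (S)-1-phenylethylamine (12), C[C@H](N)c1ccccc1
Why: aminolysis of the lactone under bifunctional catalysis gives two diastereomeric hydroxy amides, a classical resolution that fixes the absolute configuration of the norbornane.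

Step 8
Reactants: 13 unsaturated hydroxy amide
Product: 14 N-[(S)-1-phenylethyl]-1-(2-hydroxyethyl)-6-endo-isopropyl-3-endo-methoxybicyclo[2.2.1]heptane-2-exo-carboxamide
Conditions: H2 (1 atm), Pd/C, EtOAc, 23 °C
Reagents that add atoms: none
Why: heterogeneous hydrogenation of the strained trisubstituted norbornene from the exo face (the endo face carries the endo OMe and endo H of the other two-carbon bridge) pushes the isopropyl group endo.

Step 9
Reactants: 14 saturated hydroxy amide
Product: 15 1-(2-hydroxyethyl)-6-endo-isopropyl-3-endo-methoxybicyclo[2.2.1]heptane-2-exo-carboxylic acid δ-lactone (single enantiomer)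
Conditions: 1 M H2SO4, 1,4-dioxane, 90 °C
Reagents that add atoms: none
Why: acid-promoted N-to-O acyl transfer (relactonisation) releases the resolving amine without touching a stereocentre.

Step 10
Reactants: 15 saturated δ-lactone
Product: 16 the corresponding δ-lactol (anomers)
Conditions: DIBAL-H, CH2Cl2, −78 °C
Reagents that add atoms: none
Why: partial reduction of the lactone stops at the tetrahedral aluminium acetal, which gives the lactol on work-up.

Step 11
Reactants: 16 δ-lactol; 17 2-(triphenyl-λ5-phosphanylidene)propanal
Product: 18 (E)-3-[1-(2-hydroxyethyl)-6-endo-isopropyl-3-endo-methoxybicyclo[2.2.1]heptan-2-exo-yl]-2-methylprop-2-enal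
Conditions: 17, PhMe, 90 °C; the product is used at once
Reagents that add atoms: 2-(triphenyl-λ5-phosphanylidene)propanal (17), CC(C=O)=P(c1ccccc1)(c1ccccc1)c1ccccc1
Why: Wittig olefination of the open hydroxy-aldehyde form with the stabilised formyl ylide under neutral conditions should give the (E)-trisubstituted enal and frees the primary alcohol of the former tether.

Step 12
Reactants: 18 hydroxy enal
Product: 19 (E)-3-[1-(2-iodoethyl)-6-endo-isopropyl-3-endo-methoxybicyclo[2.2.1]heptan-2-exo-yl]-2-methylprop-2-enal
Conditions: I2, PPh3, imidazole, CH2Cl2, 0 °C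
Reagents that add atoms: iodine, II
Why: Appel-type iodination of the primary alcohol under non-basic conditions leaves the enal intact and removes the hydroxyl that could add to it.

Step 13
Reactants: 19 iodo enal; 20 methyltriphenylphosphonium bromide
Product: 21 1-(2-iodoethyl)-6-endo-isopropyl-3-endo-methoxy-2-exo-[(1E)-2-methylbuta-1,3-dien-1-yl]bicyclo[2.2.1]heptane
Conditions: 20, KHMDS, THF, 0 °C; then 19, −78 to 0 °C
Reagents that add atoms: methyltriphenylphosphonium bromide (20), C[P+](c1ccccc1)(c1ccccc1)c1ccccc1.[Br-]
Why: Wittig methylenation of the aldehyde, which reacts with the unstabilised ylide far faster than the primary iodide is alkylated, completes the (E)-2-methyl-1,3-diene.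

Step 14
Reactants: 21 iodo diene; 22 lithium acetylide–ethylenediamine complex
Product: 23 1-(but-3-yn-1-yl)-6-endo-isopropyl-3-endo-methoxy-2-exo-[(1E)-2-methylbuta-1,3-dien-1-yl]bicyclo[2.2.1]heptane
Conditions: 22, DMSO, 23 °C
Reagents that add atoms: lithium acetylide–ethylenediamine complex (22), [Li+].[C-]#C.NCCN
Why: SN2 alkynylation of the unhindered primary iodide brings in the two dienophile carbons.

Step 15
Reactants: 23 dienyne
Product: 25 1-[(E)-4-bromo-3-methylbut-3-en-1-yl]-6-endo-isopropyl-3-endo-methoxy-2-exo-[(1E)-2-methylbuta-1,3-dien-1-yl]bicyclo[2.2.1]heptane, via alkenylalane 24 (not isolated)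
Conditions: Me3Al, Cp2ZrCl2 (cat.), (CH2Cl)2, 23 °C; then NBS, THF, −30 °C
Reagents that add atoms: trimethylaluminium, C[Al](C)C; N-bromosuccinimide, O=C1CCC(=O)N1Br
Why: Zr-catalysed syn-methylalumination of the terminal alkyne (Negishi carboalumination: Me to the internal carbon, Al to the terminus) followed by brominolysis of the C–Al bond with retention should give the (E)-1-bromo-2-methylalkene with Br cis to the new methyl.

Step 16
Reactants: 25 bromo triene
Product: 26 tetracyclic bromoalkene (target skeleton with a C(Me)=CH double bond in ring A in place of the two carbinol carbons; rings A/B trans-fused; Br equatorial and cis to the angular methyl)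
Conditions: BHT, NaHCO3 (solid), degassed PhMe (5 mM), 200 °C, sealed tube
Reagents that add atoms: none
Why: thermal suprafacial [4+2] cycloaddition (intramolecular Diels–Alder reaction) of an (E)-1,7,9-decatriene, the closest known type being the thermal cyclisation of unactivated decatrienes, including 2-methyl-substituted dienophiles that deliver angular methyl groups, to trans-fused octalins; the rigid norbornane with its quaternary bridgehead holds the two chains gauche and raises the effective molarity. Ring B closes as the tether ring of a fused (type 1) cyclisation by the bond between the two ring-fusion carbons, whereas ring A is the cyclohexene of the cycloaddition itself and is complete only when the second σ-bond (CHBr–CH2) has formed, so it is the last ring to close. The ring-fusion CH is set relative to the norbornane CH by allylic 1,3-strain: the methyl on the internal diene carbon forces the norbornane C–H into the diene plane, and the bridgehead-borne dienophile can then reach only one diene face (the two H atoms end up anti). The quaternary C–Me and the CHBr centres follow from suprafacial addition of the (E)-bromoalkene (Br cis to Me), which places Br equatorial and cis to the angular methyl. The selectivity needed is anti (trans-fused) over syn (cis-fused): with the norbornane fixing the torsion at one end of the tether and the 1,3-strain fixing it at the diene end, only the anti transition state keeps the four-atom tether in a chair (angular methyl axial, Br endo), whereas the syn one needs a boat. The bromoalkene is chosen as dienophile so that no later substitution at the neopentyl CHBr carbon is required.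

Step 17
Reactants: 26 tetracyclic bromoalkene
Product: 27 β-epoxide of 26 (oxirane on the face opposite the angular methyl)
Conditions: mCPBA, NaHCO3, CH2Cl2, 0 °C
Reagents that add atoms: meta-chloroperoxybenzoic acid, OOC(=O)c1cccc(Cl)c1
Why: Prilezhaev epoxidation of the only alkene, the peracid approaching the trisubstituted ring-A double bond anti to the axial angular methyl of the rigid trans-decalin.

Step 18
Reactants: 27 β-epoxide
Product: 28 CNP0130529.1 (target)
Conditions: HClO4 (cat.), THF–H2O, 0 to 23 °C
Reagents that add atoms: water, O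
Why: acid-catalysed epoxide hydrolysis in which the Markovnikov and the trans-diaxial (Fürst–Plattner) preferences coincide: water attacks the tertiary carbon axially with inversion, giving the axial tertiary OH syn to the angular methyl and the axial secondary OH with retention, i.e. the trans-diol of the target.

**Compound list**

1 | cyclopentanone | O=C1CCCC1 | starting material
2 | acetone | CC(C)=O | starting material
3 | 2-(propan-2-ylidene)cyclopentan-1-one | CC(C)=C1CCCC1=O | intermediate
4 | 2-isopropylcyclopent-2-en-1-one | CC(C)C1=CCCC1=O | intermediate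
5 | ethyl acetate | CCOC(C)=O | starting material
6 | ethyl 2-(1-hydroxy-2-isopropylcyclopent-2-en-1-yl)acetate (racemic) | CCOC(=O)CC1(O)CCC=C1C(C)C | intermediate
7 | 1-(2-hydroxyethyl)-2-isopropylcyclopent-2-en-1-ol (racemic) | OCCC1(O)CCC=C1C(C)C | intermediate
8 | (E)-3-methoxyacrylic acid | CO/C=C/C(O)=O | starting material
9 | 2-(1-hydroxy-2-isopropylcyclopent-2-en-1-yl)ethyl (E)-3-methoxyacrylate (racemic) | CO/C=C/C(=O)OCCC1(O)CCC=C1C(C)C | intermediate
10 | 2-(2-isopropylcyclopenta-1,3-dien-1-yl)ethyl (E)-3-methoxyacrylate (reacting tautomer; not isolated) | CO/C=C/C(=O)OCCC1=C(C(C)C)C=CC1 | intermediate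
11 | racemic 1-(2-hydroxyethyl)-6-isopropyl-3-endo-methoxybicyclo[2.2.1]hept-5-ene-2-exo-carboxylic acid δ-lactone (the enantiomer that is carried on is drawn) | CO[C@H]1[C@H]2C=C(C(C)C)[C@]3(CCOC(=O)[C@H]13)C2 | intermediate
12 | (S)-1-phenylethylamine | C[C@H](N)c1ccccc1 | starting material
13 | N-[(S)-1-phenylethyl]-1-(2-hydroxyethyl)-6-isopropyl-3-endo-methoxybicyclo[2.2.1]hept-5-ene-2-exo-carboxamide (single diastereomer) | CO[C@H]1[C@H]2C=C(C(C)C)[C@](CCO)(C2)[C@@H]1C(=O)N[C@@H](C)c1ccccc1 | intermediate
14 | N-[(S)-1-phenylethyl]-1-(2-hydroxyethyl)-6-endo-isopropyl-3-endo-methoxybicyclo[2.2.1]heptane-2-exo-carboxamide | CO[C@H]1[C@H]2C[C@@H](C(C)C)[C@](CCO)(C2)[C@@H]1C(=O)N[C@@H](C)c1ccccc1 | intermediate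
15 | 1-(2-hydroxyethyl)-6-endo-isopropyl-3-endo-methoxybicyclo[2.2.1]heptane-2-exo-carboxylic acid δ-lactone (single enantiomer) | CO[C@H]1[C@H]2C[C@@H](C(C)C)[C@]3(CCOC(=O)[C@H]13)C2 | intermediate
16 | δ-lactol of 15 (anomers) | CO[C@H]1[C@H]2C[C@@H](C(C)C)[C@]3(CCOC(O)[C@H]13)C2 | intermediate
17 | 2-(triphenyl-λ5-phosphanylidene)propanal | CC(C=O)=P(c1ccccc1)(c1ccccc1)c1ccccc1 | starting material
18 | (E)-3-[1-(2-hydroxyethyl)-6-endo-isopropyl-3-endo-methoxybicyclo[2.2.1]heptan-2-exo-yl]-2-methylprop-2-enal | CO[C@H]1[C@H]2C[C@@H](C(C)C)[C@](CCO)(C2)[C@@H]1/C=C(\C)C=O | intermediate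
19 | (E)-3-[1-(2-iodoethyl)-6-endo-isopropyl-3-endo-methoxybicyclo[2.2.1]heptan-2-exo-yl]-2-methylprop-2-enal | CO[C@H]1[C@H]2C[C@@H](C(C)C)[C@](CCI)(C2)[C@@H]1/C=C(\C)C=O | intermediate
20 | methyltriphenylphosphonium bromide | C[P+](c1ccccc1)(c1ccccc1)c1ccccc1.[Br-] | starting material
21 | 1-(2-iodoethyl)-6-endo-isopropyl-3-endo-methoxy-2-exo-[(1E)-2-methylbuta-1,3-dien-1-yl]bicyclo[2.2.1]heptane | CO[C@H]1[C@H]2C[C@@H](C(C)C)[C@](CCI)(C2)[C@@H]1/C=C(\C)C=C | intermediate
22 | lithium acetylide–ethylenediamine complex | [Li+].[C-]#C.NCCN | starting material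
23 | 1-(but-3-yn-1-yl)-6-endo-isopropyl-3-endo-methoxy-2-exo-[(1E)-2-methylbuta-1,3-dien-1-yl]bicyclo[2.2.1]heptane | CO[C@H]1[C@H]2C[C@@H](C(C)C)[C@](CCC#C)(C2)[C@@H]1/C=C(\C)C=C | intermediate
24 | (E)-alkenyl(dimethyl)alane from syn-methylalumination of 23 (Al cis to the new methyl; not isolated) | CO[C@H]1[C@H]2C[C@@H](C(C)C)[C@](CC/C(C)=C/[Al](C)C)(C2)[C@@H]1/C=C(\C)C=C | intermediate
25 | 1-[(E)-4-bromo-3-methylbut-3-en-1-yl]-6-endo-isopropyl-3-endo-methoxy-2-exo-[(1E)-2-methylbuta-1,3-dien-1-yl]bicyclo[2.2.1]heptane | CO[C@H]1[C@H]2C[C@@H](C(C)C)[C@](CC/C(C)=C/Br)(C2)[C@@H]1/C=C(\C)C=C | intermediate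
26 | tetracyclic bromoalkene (target skeleton with C(Me)=CH in ring A; trans-fused; Br equatorial and cis to the angular methyl) | CO[C@H]1[C@H]2C[C@@H](C(C)C)[C@]3(CC[C@@]4(C)[C@H]([C@H]13)C(C)=CC[C@@H]4Br)C2 | intermediate
27 | β-epoxide of 26 (oxirane anti to the angular methyl) | CO[C@H]1[C@H]2C[C@@H](C(C)C)[C@]3(CC[C@@]4(C)[C@H]([C@H]13)[C@@]5(C)O[C@H]5C[C@@H]4Br)C2 | intermediate
28 | CNP0130529.1 | CO[C@H]1[C@H]2C[C@@H](C(C)C)[C@]3(CC[C@@]4(C)[C@H]([C@H]13)[C@](C)(O)[C@@H](O)C[C@@H]4Br)C2 | target

**Step count and risks**

Total step count: 18. Longest linear sequence: 18 steps (cyclopentanone to target); every other component is a purchased reagent.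

The three steps most likely to fail:

1. Step 16 (key step). The cycloaddition of the unactivated, trisubstituted bromoalkene may be too slow at temperatures the substrate tolerates, so that loss of HBr or E/Z isomerisation of the dienophile competes, and the chair/boat discrimination between the anti and syn transition states may be smaller than expected.
Fallback (activated dienophile, C–Br bond made after the cycloaddition), from 25 back to 26: copper-catalysed coupling of 25 with sodium benzenesulfinate (CuI, L-proline sodium salt, DMSO, 90 °C) should give, with retention of geometry, the (E)-alkenyl phenyl sulfone F1. This sulfonyl-activated triene should cyclise at 110–130 °C through the same anti transition state (sulfonyl endo) to the trans-fused sulfone cycloadduct F2. Deprotonation α to sulfur (LDA, THF, −78 °C) and oxidation of the carbanion with bis(trimethylsilyl) peroxide (oxidative desulfonylation) should give the β,γ-unsaturated ring-A ketone F3. L-Selectride (equatorial hydride delivery, −78 °C) should give the axial alcohol F4, and bromination with inversion (CBr4, P(n-Oct)3, PhMe, 70 °C) returns to 26.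

2. Step 6. The ester tether has to adopt its disfavoured s-cis form and the β-methoxy group deactivates the dienophile, so dimerisation or polymerisation of the cyclopentadiene may outrun the cyclisation.
Fallback (more reactive dienophile, C–O bond installed after the cycloaddition), from 7 back to 11: esterification of 7 with (E)-3-(pinacolboryl)acrylic acid (EDC, DMAP) gives the boryl acrylate F5. Dehydration as in step 6 gives the cyclopentadiene F6 (not isolated), whose doubly activated dienophile should cyclise below 100 °C, under the same tether control, to the endo-boryl lactone F7. Oxidation of the C–B bond with retention (NaBO3·4H2O, THF–H2O) gives the endo-hydroxy lactone F8, and O-methylation (Me3OBF4, proton sponge, CH2Cl2) returns to 11.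

3. Step 11. Olefination of the hindered, α-branched aldehyde masked as a lactol may be sluggish, and the hydroxy enal formed may cyclise by intramolecular oxa-Michael addition before it is iodinated.
Fallback (lactone opened as an amide, hydroxyl masked until the enal is in place), from 15 back to 19: opening of 15 with Me(MeO)NH·HCl/Me3Al gives the hydroxy Weinreb amide F9. Silylation (TBSCl, imidazole) gives the silyl ether F10, and DIBAL-H (−78 °C) the aldehyde F11. Wittig reaction with 17 gives the silyl-protected enal F12, and direct conversion of the silyl ether into the iodide (PPh3, I2, CH2Cl2) returns to 19 without a free hydroxyl ever facing the enal.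

**Further compounds**

F1 | step 16 | (E)-alkenyl phenyl sulfone analogue of 25 (sulfonyl cis to the methyl) | CO[C@H]1[C@H]2C[C@@H](C(C)C)[C@](CC/C(C)=C/S(=O)(=O)c3ccccc3)(C2)[C@@H]1/C=C(\C)C=C
F2 | step 16 | trans-fused sulfone cycloadduct (PhSO2 in place of Br in 26) | CO[C@H]1[C@H]2C[C@@H](C(C)C)[C@]3(CC[C@@]4(C)[C@H]([C@H]13)C(C)=CC[C@@H]4S(=O)(=O)c5ccccc5)C2
F3 | step 16 | β,γ-unsaturated ring-A ketone (C=O in place of CHBr in 26) | CO[C@H]1[C@H]2C[C@@H](C(C)C)[C@]3(CC[C@@]4(C)[C@H]([C@H]13)C(C)=CCC4=O)C2
F4 | step 16 | axial alcohol (OH trans to the angular methyl; epimeric position to Br in 26) | CO[C@H]1[C@H]2C[C@@H](C(C)C)[C@]3(CC[C@@]4(C)[C@H]([C@H]13)C(C)=CC[C@H]4O)C2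
F5 | step 6 | 2-(1-hydroxy-2-isopropylcyclopent-2-en-1-yl)ethyl (E)-3-(pinacolboryl)acrylate (racemic) | CC(C)C1=CCCC1(O)CCOC(=O)/C=C/B1OC(C)(C)C(C)(C)O1
F6 | step 6 | 2-(2-isopropylcyclopenta-1,3-dien-1-yl)ethyl (E)-3-(pinacolboryl)acrylate (not isolated) | CC(C)C1=C(CCOC(=O)/C=C/B2OC(C)(C)C(C)(C)O2)CC=C1
F7 | step 6 | racemic 3-endo-(pinacolboryl) analogue of lactone 11 | CC1(C)OB(OC1(C)C)[C@H]1[C@H]2C=C(C(C)C)[C@]3(CCOC(=O)[C@H]13)C2
F8 | step 6 | racemic 3-endo-hydroxy analogue of lactone 11 | O[C@H]1[C@H]2C=C(C(C)C)[C@]3(CCOC(=O)[C@H]13)C2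
F9 | step 11 | hydroxy Weinreb amide from 15 | CO[C@H]1[C@H]2C[C@@H](C(C)C)[C@](CCO)(C2)[C@@H]1C(=O)N(C)OC
F10 | step 11 | TBS ether of F9 | CO[C@H]1[C@H]2C[C@@H](C(C)C)[C@](CCO[Si](C)(C)C(C)(C)C)(C2)[C@@H]1C(=O)N(C)OC
F11 | step 11 | TBS-protected 2-exo-carbaldehyde | CO[C@H]1[C@H]2C[C@@H](C(C)C)[C@](CCO[Si](C)(C)C(C)(C)C)(C2)[C@@H]1C=O
F12 | step 11 | TBS ether of enal 18 | CO[C@H]1[C@H]2C[C@@H](C(C)C)[C@](CCO[Si](C)(C)C(C)(C)C)(C2)[C@@H]1/C=C(\C)C=O
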